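The nine-membered carbocycle is disconnected at the C10–C11 bond (C10 = ring CH2 between the epoxide and the exocyclic methylene; C11 = the methylene-bearing ring carbon). The C8–C9 epoxide next to the C7 carbinol is read as an oxidised (Z)-allylic alcohol, so that C8=C9, C10 and C11=C19 form a skipped diene: the retron of an Alder-ene reaction. A ruthenium-catalysed ene cyclisation of a trans-4,5-disubstituted δ-lactone carrying an ethynyl group (C11≡C19) and a 3-hydroxy-3-methylhex-5-enyl chain (C5–C10) should close the ring, create the exocyclic methylene and shift the olefin to C8=C9 in one operation. Directed epoxidation and an aldol condensation finish the synthesis.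

Key step: step 8

Atom labels: lactone O2, C1 (OCH2), C3 (C=O), C4; ring-fusion carbons C4a and C11a; carbocycle C5 to C11; C18 = methyl on C7; C19 = methylene on C11; side chain C12 to C15. Ring A = nine-membered carbocycle, ring B = δ-lactone.
Remark: in the target the C8–C9 epoxide is cis-disubstituted and lies on the same face of ring A as the C7 hydroxyl; the ring fusion is trans.
Assumption: (R)-3,3′-dibromo-BINOL is taken as the antipode that delivers allyl to the Re face of the ketone in step 4; if a model ketone shows the opposite sense, the (S)-diol is used.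

Step 1
Reactants: 1 2-[(tert-butyldimethylsilyl)oxy]acetaldehyde; 2 nitromethane
Product: 5 tert-butyldimethyl{[(2E)-3-nitroprop-2-en-1-yl]oxy}silane, via nitro aldol 3 (not isolated), via nitro aldol mesylate 4 (not isolated)
Conditions: Et3N (0.1 equiv), THF, 0 °C; then MsCl, Et3N (2.2 equiv), CH2Cl2, −20 → 0 °C
Reagents that add atoms: none
Why: Henry addition followed by mesylation and E1cB loss of methanesulfonate should give the conjugated nitroalkene as its more stable E isomer.

Step 2
Reactants: 5 tert-butyldimethyl{[(2E)-3-nitroprop-2-en-1-yl]oxy}silane; 6 methyl 4-oxobutanoate; 7 1-(triphenyl-λ5-phosphanylidene)propan-2-one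
Product: 9 methyl (3S,4E)-3-[(2R)-1-[(tert-butyldimethylsilyl)oxy]-3-nitropropan-2-yl]-6-oxohept-4-enoate, via nitro aldehyde 8 (not isolated)
Conditions: (S)-α,α-diphenylprolinol trimethylsilyl ether (10 mol %), 4-nitrophenol (10 mol %), PhMe, 0 °C → rt; then 7, rt
Reagents that add atoms: none
Why: Enamine-catalysed asymmetric Michael addition through the anti-enamine and a synclinal transition state should set C4a and C11a syn under catalyst control (the relationship that becomes the trans ring fusion), and the in situ Wittig olefination with the stabilised ylide traps the epimerisable aldehyde as the (E)-enone.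

Step 3
Reactants: 9 methyl (3S,4E)-3-[(2R)-1-[(tert-butyldimethylsilyl)oxy]-3-nitropropan-2-yl]-6-oxohept-4-enoate
Product: 10 methyl (3R)-3-[(2R)-1-[(tert-butyldimethylsilyl)oxy]-3-nitropropan-2-yl]-6-oxoheptanoate
Conditions: H2 (1 atm), RhCl(PPh3)3 (5 mol %), PhMe, rt
Reagents that add atoms: none
Why: Homogeneous rhodium-catalysed hydrogenation should reduce the disubstituted enone olefin and leave the aliphatic nitro group, ketone, ester and silyl ether untouched.

Step 4
Reactants: 10 methyl (3R)-3-[(2R)-1-[(tert-butyldimethylsilyl)oxy]-3-nitropropan-2-yl]-6-oxoheptanoate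
Product: 11 methyl (3R,6S)-3-[(2R)-1-[(tert-butyldimethylsilyl)oxy]-3-nitropropan-2-yl]-6-hydroxy-6-methylnon-8-enoate
Conditions: allylB(OiPr)2, (R)-3,3′-dibromo-BINOL (15 mol %), PhCF3/PhMe, −35 °C → rt; aqueous work-up
Reagents that add atoms: allyldiisopropoxyborane, C=CCB(OC(C)C)OC(C)C
Why: Chiral-diol-catalysed asymmetric allylboration of the methyl ketone through a closed chair transition state should deliver allyl to the Re face and set C7 as S under catalyst control, and the neutral boron reagent tolerates the acidic nitro group and removes the ketone before any base is used.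

Step 5
Reactants: 11 methyl (3R,6S)-3-[(2R)-1-[(tert-butyldimethylsilyl)oxy]-3-nitropropan-2-yl]-6-hydroxy-6-methylnon-8-enoate
Product: 13 methyl (3R,6S)-3-[(2S)-1-[(tert-butyldimethylsilyl)oxy]-3-oxopropan-2-yl]-6-hydroxy-6-methylnon-8-enoate, via sodium nitronate 12 (not isolated)
Conditions: NaOMe, MeOH, 0 °C; then aq. TiCl3, NH4OAc, THF, 0 °C → rt
Reagents that add atoms: water, O
Why: Reductive Nef reaction, in which trivalent titanium reduces the nitronate to the imine that hydrolyses at buffered pH, should give the aldehyde while the terminal olefin, tertiary alcohol and silyl ether survive.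

Step 6
Reactants: 13 methyl (3R,6S)-3-[(2S)-1-[(tert-butyldimethylsilyl)oxy]-3-oxopropan-2-yl]-6-hydroxy-6-methylnon-8-enoate
Product: 14 methyl (3R,6S)-3-[(2R)-1-[(tert-butyldimethylsilyl)oxy]but-3-yn-2-yl]-6-hydroxy-6-methylnon-8-enoate
Conditions: dimethyl (1-diazo-2-oxopropyl)phosphonate, K2CO3, MeOH, 0 °C → rt
Reagents that add atoms: dimethyl (1-diazo-2-oxopropyl)phosphonate, CC(=O)C(=[N+]=[N-])P(=O)(OC)OC
Why: Seyferth–Gilbert homologation with the Ohira–Bestmann reagent should convert the aldehyde into the terminal alkyne under carbonate conditions mild enough to keep the adjacent C11a centre of a β-silyloxy aldehyde.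

Step 7
Reactants: 14 methyl (3R,6S)-3-[(2R)-1-[(tert-butyldimethylsilyl)oxy]but-3-yn-2-yl]-6-hydroxy-6-methylnon-8-enoate
Product: 16 (4R,5R)-5-ethynyl-4-[(3S)-3-hydroxy-3-methylhex-5-en-1-yl]oxan-2-one, via hydroxy ester 15 (not isolated)
Conditions: camphorsulfonic acid (cat.), MeOH, rt; then PhMe, 50 °C
Reagents that add atoms: none
Why: Acid-catalysed methanolysis of the primary silyl ether followed by lactonisation of the δ-hydroxy ester should give the six-membered lactone, since the tertiary alcohol could only form a seven-membered ring.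

Step 8
Reactants: 16 (4R,5R)-5-ethynyl-4-[(3S)-3-hydroxy-3-methylhex-5-en-1-yl]oxan-2-one
Product: 17 (4aR,7S,8Z,11aR)-7-hydroxy-7-methyl-11-methylidene-4,4a,5,6,7,10,11,11a-octahydro-1H-cyclonona[c]pyran-3-one
Conditions: [CpRu(MeCN)3]PF6 (10 mol %), acetone, 0.002 M, rt → 50 °C
Reagents that add atoms: none
Why: Proposed new method: the ruthenium-catalysed alkene–alkyne coupling (formal Alder-ene reaction), established for open-chain partners and for macrocyclisation, is here asked to close a nine-membered ring; the cationic CpRu fragment should bind the terminal alkyne and the monosubstituted olefin, form a ruthenacyclopentene with creation of the C10–C11 bond, then lose an allylic C8 hydrogen by β-hydride elimination and transfer it to C19 by reductive elimination. Ring A is closed 9-exo-dig with respect to the alkyne (C19 stays outside as the exocyclic methylene) and 9-endo-trig with respect to the alkene, so that C8=C9 ends inside the ring next to the C7 carbinol. No stereocentre is formed or touched, and C4a, C11a and C7 are carried through unchanged. The step needs bond formation at the internal alkyne carbon (attack at C19 would give a ten-membered ring) and Z geometry at C8=C9: the first is the normal preference of this catalyst for terminal alkynes with a branched propargylic carbon (here C11a), and the second is expected because C7 and C11 are joined by a four-atom tether that is spanned most easily from the cisoid arrangement of C7 and C10 in the ring-fused ruthenacycle. The E olefin that dominates open-chain couplings is the main risk; high dilution suppresses intermolecular coupling, and the catalyst tolerates the free tertiary alcohol and the lactone.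

Step 9
Reactants: 17 (4aR,7S,8Z,11aR)-7-hydroxy-7-methyl-11-methylidene-4,4a,5,6,7,10,11,11a-octahydro-1H-cyclonona[c]pyran-3-one
Product: 18 (4aR,7S,8R,9R,11aR)-8,9-epoxy-7-hydroxy-7-methyl-11-methylidenedecahydro-1H-cyclonona[c]pyran-3-one
Conditions: VO(acac)2 (5 mol %), t-BuOOH, CH2Cl2, 0 °C
Reagents that add atoms: tert-butyl hydroperoxide, CC(C)(C)OO
Why: Vanadium-catalysed hydroxyl-directed epoxidation should deliver oxygen from the vanadate ester of the C7 alcohol to the neighbouring (Z)-olefin on the face syn to the hydroxyl, as is general for cyclic (Z)-allylic alcohols, which sets C8 and C9 as the cis-epoxide and leaves the undirected exocyclic methylene alone.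

Step 10
Reactants: 18 (4aR,7S,8R,9R,11aR)-8,9-epoxy-7-hydroxy-7-methyl-11-methylidenedecahydro-1H-cyclonona[c]pyran-3-one
Product: 19 (4aR,7S,8R,9R,11aR)-8,9-epoxy-7-methyl-11-methylidene-7-[(triethylsilyl)oxy]decahydro-1H-cyclonona[c]pyran-3-one
Conditions: Et3SiOTf, 2,6-lutidine, CH2Cl2, −78 °C
Reagents that add atoms: triethylsilyl trifluoromethanesulfonate, CC[Si](CC)(CC)OS(=O)(=O)C(F)(F)F
Why: Silylation of the hindered tertiary alcohol with the silyl triflate should mask the only acidic hydroxyl before enolate chemistry and prevent alkoxide-induced epoxide migration.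

Step 11
Reactants: 20 3-methylbut-2-enal; 21 vinylmagnesium bromide
Product: 22 5-methylhexa-1,4-dien-3-ol (racemic)
Conditions: THF, −78 → 0 °C; then sat. aq. NH4Cl
Reagents that add atoms: none
Why: Grignard 1,2-addition to the enal should give the racemic bis-allylic alcohol.

Step 12
Reactants: 22 5-methylhexa-1,4-dien-3-ol (racemic)
Product: 23 (1S)-1-[(2S)-3,3-dimethyloxiran-2-yl]prop-2-en-1-ol
Conditions: Ti(OiPr)4 (10 mol %), L-(+)-diisopropyl tartrate (15 mol %), t-BuOOH (0.45 equiv), 4 Å MS, CH2Cl2, −20 °C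
Reagents that add atoms: tert-butyl hydroperoxide, CC(C)(C)OO
Why: Sharpless kinetic resolution should epoxidise the fast-reacting (S)-alcohol at its electron-rich trisubstituted olefin to the erythro epoxy alcohol, which sets C14 by reagent control and selects C13, while the (R)-alcohol and the vinyl group react more slowly and the unreacted alcohol is separated.

Step 13
Reactants: 23 (1S)-1-[(2S)-3,3-dimethyloxiran-2-yl]prop-2-en-1-ol
Product: 24 {[(1S)-1-[(2S)-3,3-dimethyloxiran-2-yl]prop-2-en-1-yl]oxy}triethylsilane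
Conditions: Et3SiCl, imidazole, CH2Cl2, 0 °C
Reagents that add atoms: chlorotriethylsilane, CC[Si](Cl)(CC)CC
Why: Standard silylation protects the secondary alcohol as a triethylsilyl ether that survives ozonolysis and enolate chemistry and is removed at the end together with the C7 silyl ether.

Step 14
Reactants: 24 {[(1S)-1-[(2S)-3,3-dimethyloxiran-2-yl]prop-2-en-1-yl]oxy}triethylsilane
Product: 26 (2R)-2-[(2S)-3,3-dimethyloxiran-2-yl]-2-[(triethylsilyl)oxy]acetaldehyde, via ozonide 25 (not isolated)
Conditions: O3, CH2Cl2, −78 °C; then PPh3, −78 °C → rt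
Reagents that add atoms: ozone, [O-][O+]=O
Why: Ozonolysis of the only olefin with reductive work-up should give the α-silyloxy aldehyde without touching the epoxide, and the aldehyde is used at once.

Step 15
Reactants: 19 (4aR,7S,8R,9R,11aR)-8,9-epoxy-7-methyl-11-methylidene-7-[(triethylsilyl)oxy]decahydro-1H-cyclonona[c]pyran-3-one; 26 (2R)-2-[(2S)-3,3-dimethyloxiran-2-yl]-2-[(triethylsilyl)oxy]acetaldehyde
Product: 27 aldol adduct: 19 bearing at C4 a (2S)-2-[(2S)-3,3-dimethyloxiran-2-yl]-1-hydroxy-2-[(triethylsilyl)oxy]ethyl group (mixture of epimers at C4 and C12)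
Conditions: LDA, THF, −78 °C; then 26, −78 °C; then sat. aq. NH4Cl
Reagents that add atoms: none
Why: Aldol addition of the lithium enolate of the δ-lactone, whose only acidic hydrogens are at C4, should join the fragments, and the two new centres at C4 and C12 are removed in the next step so their configuration does not matter.

Step 16
Reactants: 27 aldol adduct (mixture of epimers at C4 and C12)
Product: 29 (4E,4aS,7S,8R,9R,11aR)-4-{(2S)-2-[(2S)-3,3-dimethyloxiran-2-yl]-2-[(triethylsilyl)oxy]ethylidene}-8,9-epoxy-7-methyl-11-methylidene-7-[(triethylsilyl)oxy]octahydro-1H-cyclonona[c]pyran-3-one, via aldol mesylate 28 (not isolated)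
Conditions: MsCl, Et3N, CH2Cl2, −20 °C; then DBU, 0 °C → rt
Reagents that add atoms: none
Why: Mesylation and E1cB elimination through the lactone enolate should converge both aldol epimers on the conjugated alkylidene lactone, expected as the more stable E isomer with the C12 hydrogen syn to the carbonyl.

Step 17
Reactants: 29 bis(triethylsilyl) ether of the target
Product: 30 (4E,4aS,7S,8R,9R,11aR)-4-{(2S)-2-[(2S)-3,3-dimethyloxiran-2-yl]-2-hydroxyethylidene}-8,9-epoxy-7-hydroxy-7-methyl-11-methylideneoctahydro-1H-cyclonona[c]pyran-3-one (CNP0147265.1)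
Conditions: TBAF, AcOH (1:1), THF, 0 °C → rt
Reagents that add atoms: none
Why: Fluoride-mediated desilylation buffered with acetic acid should free both hydroxyls without the alkoxide-induced Payne rearrangement that either epoxy alcohol could undergo.

Compound list
1 | 2-[(tert-butyldimethylsilyl)oxy]acetaldehyde | CC(C)(C)[Si](C)(C)OCC=O | starting material
2 | nitromethane | C[N+](=O)[O-] | starting material
3 | 1-[(tert-butyldimethylsilyl)oxy]-3-nitropropan-2-ol (racemic, not isolated) | CC(C)(C)[Si](C)(C)OCC(O)C[N+](=O)[O-] | intermediate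
4 | 1-[(tert-butyldimethylsilyl)oxy]-3-nitropropan-2-yl methanesulfonate (racemic, not isolated) | CC(C)(C)[Si](C)(C)OCC(OS(C)(=O)=O)C[N+](=O)[O-] | intermediate
5 | tert-butyldimethyl{[(2E)-3-nitroprop-2-en-1-yl]oxy}silane | CC(C)(C)[Si](C)(C)OC/C=C/[N+](=O)[O-] | intermediate
6 | methyl 4-oxobutanoate | COC(=O)CCC=O | starting material
7 | 1-(triphenyl-λ5-phosphanylidene)propan-2-one | CC(=O)C=P(c1ccccc1)(c1ccccc1)c1ccccc1 | starting material
8 | methyl (3R,4R)-4-{[(tert-butyldimethylsilyl)oxy]methyl}-3-formyl-5-nitropentanoate (not isolated) | COC(=O)C[C@@H](C=O)[C@H](C[N+](=O)[O-])CO[Si](C)(C)C(C)(C)C | intermediate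
9 | methyl (3S,4E)-3-[(2R)-1-[(tert-butyldimethylsilyl)oxy]-3-nitropropan-2-yl]-6-oxohept-4-enoate | COC(=O)C[C@@H](/C=C/C(C)=O)[C@H](C[N+](=O)[O-])CO[Si](C)(C)C(C)(C)C | intermediate
10 | methyl (3R)-3-[(2R)-1-[(tert-butyldimethylsilyl)oxy]-3-nitropropan-2-yl]-6-oxoheptanoate | COC(=O)C[C@@H](CCC(C)=O)[C@H](C[N+](=O)[O-])CO[Si](C)(C)C(C)(C)C | intermediate
11 | methyl (3R,6S)-3-[(2R)-1-[(tert-butyldimethylsilyl)oxy]-3-nitropropan-2-yl]-6-hydroxy-6-methylnon-8-enoate | COC(=O)C[C@@H](CC[C@](C)(O)CC=C)[C@H](C[N+](=O)[O-])CO[Si](C)(C)C(C)(C)C | intermediate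
12 | sodium nitronate of 11 (not isolated) | COC(=O)C[C@@H](CC[C@](C)(O)CC=C)[C@H](C=[N+]([O-])[O-])CO[Si](C)(C)C(C)(C)C.[Na+] | intermediate
13 | methyl (3R,6S)-3-[(2S)-1-[(tert-butyldimethylsilyl)oxy]-3-oxopropan-2-yl]-6-hydroxy-6-methylnon-8-enoate | COC(=O)C[C@@H](CC[C@](C)(O)CC=C)[C@H](C=O)CO[Si](C)(C)C(C)(C)C | intermediate
14 | methyl (3R,6S)-3-[(2R)-1-[(tert-butyldimethylsilyl)oxy]but-3-yn-2-yl]-6-hydroxy-6-methylnon-8-enoate | COC(=O)C[C@@H](CC[C@](C)(O)CC=C)[C@H](C#C)CO[Si](C)(C)C(C)(C)C | intermediate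
15 | methyl (3R,6S)-6-hydroxy-3-[(2R)-1-hydroxybut-3-yn-2-yl]-6-methylnon-8-enoate (not isolated) | COC(=O)C[C@@H](CC[C@](C)(O)CC=C)[C@H](C#C)CO | intermediate
16 | (4R,5R)-5-ethynyl-4-[(3S)-3-hydroxy-3-methylhex-5-en-1-yl]oxan-2-one | O=C1C[C@@H](CC[C@](C)(O)CC=C)[C@H](C#C)CO1 | intermediate
17 | (4aR,7S,8Z,11aR)-7-hydroxy-7-methyl-11-methylidene-4,4a,5,6,7,10,11,11a-octahydro-1H-cyclonona[c]pyran-3-one | C=C1C/C=C\[C@@](C)(O)CC[C@@H]2CC(=O)OC[C@@H]12 | intermediate
18 | (4aR,7S,8R,9R,11aR)-8,9-epoxy-7-hydroxy-7-methyl-11-methylidenedecahydro-1H-cyclonona[c]pyran-3-one | C=C1C[C@H]2O[C@H]2[C@@](C)(O)CC[C@@H]2CC(=O)OC[C@@H]12 | intermediate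
19 | (4aR,7S,8R,9R,11aR)-8,9-epoxy-7-methyl-11-methylidene-7-[(triethylsilyl)oxy]decahydro-1H-cyclonona[c]pyran-3-one | C=C1C[C@H]2O[C@H]2[C@@](C)(O[Si](CC)(CC)CC)CC[C@@H]2CC(=O)OC[C@@H]12 | intermediate
20 | 3-methylbut-2-enal | CC(C)=CC=O | starting material
21 | vinylmagnesium bromide | C=C[Mg]Br | starting material
22 | 5-methylhexa-1,4-dien-3-ol (racemic) | C=CC(O)C=C(C)C | intermediate
23 | (1S)-1-[(2S)-3,3-dimethyloxiran-2-yl]prop-2-en-1-ol | C=C[C@H](O)[C@@H]1OC1(C)C | intermediate
24 | {[(1S)-1-[(2S)-3,3-dimethyloxiran-2-yl]prop-2-en-1-yl]oxy}triethylsilane | C=C[C@H](O[Si](CC)(CC)CC)[C@@H]1OC1(C)C | intermediate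
25 | 1,2,4-trioxolane (ozonide) of 24, epimers at the ozonide carbon (not isolated) | C1(OCOO1)[C@H](O[Si](CC)(CC)CC)[C@@H]1OC1(C)C | intermediate
26 | (2R)-2-[(2S)-3,3-dimethyloxiran-2-yl]-2-[(triethylsilyl)oxy]acetaldehyde | O=C[C@H](O[Si](CC)(CC)CC)[C@@H]1OC1(C)C | intermediate
27 | aldol adduct of 19 and 26 (epimers at C4 and C12) | C=C1C[C@H]2O[C@H]2[C@@](C)(O[Si](CC)(CC)CC)CC[C@@H]2C(C(O)[C@H](O[Si](CC)(CC)CC)[C@@H]3OC3(C)C)C(=O)OC[C@@H]12 | intermediate
28 | C12 methanesulfonate of 27 (epimers at C4 and C12, not isolated) | C=C1C[C@H]2O[C@H]2[C@@](C)(O[Si](CC)(CC)CC)CC[C@@H]2C(C(OS(C)(=O)=O)[C@H](O[Si](CC)(CC)CC)[C@@H]3OC3(C)C)C(=O)OC[C@@H]12 | intermediate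
29 | (4E,4aS,7S,8R,9R,11aR)-4-{(2S)-2-[(2S)-3,3-dimethyloxiran-2-yl]-2-[(triethylsilyl)oxy]ethylidene}-8,9-epoxy-7-methyl-11-methylidene-7-[(triethylsilyl)oxy]octahydro-1H-cyclonona[c]pyran-3-one | C=C1C[C@H]2O[C@H]2[C@@](C)(O[Si](CC)(CC)CC)CC[C@@H]2/C(=C\[C@H](O[Si](CC)(CC)CC)[C@@H]3OC3(C)C)C(=O)OC[C@@H]12 | intermediate
30 | (4E,4aS,7S,8R,9R,11aR)-4-{(2S)-2-[(2S)-3,3-dimethyloxiran-2-yl]-2-hydroxyethylidene}-8,9-epoxy-7-hydroxy-7-methyl-11-methylideneoctahydro-1H-cyclonona[c]pyran-3-one (CNP0147265.1) | C=C1C[C@H]2O[C@H]2[C@@](C)(O)CC[C@@H]2/C(=C\[C@H](O)[C@@H]3OC3(C)C)C(=O)OC[C@@H]12 | target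

Total step count: 17. Longest linear sequence: 13 steps (steps 1 to 10, then 15 to 17); the side-chain aldehyde 26 takes 4 steps (11 to 14).

Steps most likely to fail

Step 8. Intermolecular coupling may outrun ring closure, the bond may form at C19 to give a ten-membered ring, or β-hydride elimination may take place from the transoid conformer and give the E olefin. The fallback uses known chemistry, closes the same C10–C11 bond by allylic alkylation, sets out from 11 and returns at 17. Acid-mediated desilylation of 11 (camphorsulfonic acid, MeOH; then PhMe, 50 °C) passes through the hydroxy nitro ester F1 and gives the nitro lactone F2. Sulfoxide-promoted allylic C–H acetoxylation (Pd(OAc)2, DMSO, benzoquinone, AcOH) should give the linear (E)-allylic acetate F3. Intramolecular Tsuji–Trost alkylation of the nitronate (Pd(PPh3)4, DBU, THF, high dilution) should close ring A to the nitro cyclononene F4, with the E olefin expected from the syn π-allyl complex. Thiyl-radical isomerisation (PhSSPh, hν, PhH) should convert it into the less strained Z isomer F5. A reductive Nef reaction (aq. TiCl3, NH4OAc, THF) gives the ketone F6, and methylenation with Zn, CH2Br2 and TiCl4 returns to 17.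

Step 16. Elimination may give the Z-alkylidene isomer, or the base may deprotonate the product at C13 and open the adjacent side-chain epoxide. The fallback sets out from 19 and 26, bypasses 27 and 28, and returns at 29. The lithium enolate of 19 (LDA, THF, −78 °C) is O-phosphorylated with ClP(O)(OEt)2 to the enol phosphate F7, which with a second equivalent of LDA rearranges by 1,3-phosphorus migration to the α-phosphono lactone F8. Horner–Wadsworth–Emmons olefination of F8 with 26 (LiCl, DBU, MeCN, 0 °C) then forms the C4=C12 bond under milder basic conditions and gives 29.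

Step 12. The rate difference between the two enantiomers may be too small, because the olefin carries a methyl group cis to the carbinol, and epoxidation of the vinyl group may compete. The fallback sets the epoxide centre by reagent control on an achiral substrate, sets out from 20 and returns at 23. Reduction of 20 (NaBH4, MeOH) gives 3-methylbut-2-en-1-ol F9. Sharpless asymmetric epoxidation (Ti(OiPr)4, L-(+)-diethyl tartrate, t-BuOOH, 4 Å MS, CH2Cl2, −20 °C) gives the epoxy alcohol F10. Parikh–Doering oxidation (SO3·pyridine, DMSO, Et3N) gives the epoxy aldehyde F11. Felkin–Anh-controlled addition of 21 (THF, −78 °C) should favour the erythro alcohol 23, which is separated from its C13 epimer.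

Further compounds
F1 | step 8 | methyl (3R,6S)-6-hydroxy-3-[(2R)-1-hydroxy-3-nitropropan-2-yl]-6-methylnon-8-enoate | COC(=O)C[C@@H](CC[C@](C)(O)CC=C)[C@H](C[N+](=O)[O-])CO
F2 | step 8 | (4R,5R)-4-[(3S)-3-hydroxy-3-methylhex-5-en-1-yl]-5-(nitromethyl)oxan-2-one | O=C1C[C@@H](CC[C@](C)(O)CC=C)[C@H](C[N+](=O)[O-])CO1
F3 | step 8 | (2E,4S)-4-hydroxy-4-methyl-6-[(4R,5R)-5-(nitromethyl)-2-oxooxan-4-yl]hex-2-en-1-yl acetate | O=C1C[C@@H](CC[C@](C)(O)/C=C/COC(C)=O)[C@H](C[N+](=O)[O-])CO1
F4 | step 8 | (4aR,7S,8E,11aR)-7-hydroxy-7-methyl-11-nitro-4,4a,5,6,7,10,11,11a-octahydro-1H-cyclonona[c]pyran-3-one (C11 epimers) | [O-][N+](=O)C1C/C=C/[C@@](C)(O)CC[C@@H]2CC(=O)OC[C@@H]12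
F5 | step 8 | (4aR,7S,8Z,11aR)-7-hydroxy-7-methyl-11-nitro-4,4a,5,6,7,10,11,11a-octahydro-1H-cyclonona[c]pyran-3-one (C11 epimers) | [O-][N+](=O)C1C/C=C\[C@@](C)(O)CC[C@@H]2CC(=O)OC[C@@H]12
F6 | step 8 | (4aR,7S,8Z,11aS)-7-hydroxy-7-methyl-4,4a,5,6,7,10-hexahydro-1H-cyclonona[c]pyran-3,11(11aH)-dione | O=C1C/C=C\[C@@](C)(O)CC[C@@H]2CC(=O)OC[C@@H]12
F7 | step 16 | diethyl enol phosphate of 19 (C3=C4 enol, phosphate on the C3 oxygen) | C=C1C[C@H]2O[C@H]2[C@@](C)(O[Si](CC)(CC)CC)CC[C@@H]2C=C(OP(=O)(OCC)OCC)OC[C@@H]12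
F8 | step 16 | 4-(diethoxyphosphoryl) derivative of 19 (C4 epimers) | C=C1C[C@H]2O[C@H]2[C@@](C)(O[Si](CC)(CC)CC)CC[C@@H]2C(P(=O)(OCC)OCC)C(=O)OC[C@@H]12
F9 | step 12 | 3-methylbut-2-en-1-ol | CC(C)=CCO
F10 | step 12 | [(2S)-3,3-dimethyloxiran-2-yl]methanol | OC[C@@H]1OC1(C)C
F11 | step 12 | (2R)-3,3-dimethyloxirane-2-carbaldehyde | O=C[C@@H]1OC1(C)C
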